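**Strategy**

Ring numbering: C1 (acetoxy carbon), C2=C3, C4 (C=O), C5 (CH–pentenyl). Everything rests on making the C4–C5 ring bond by a Piancatelli rearrangement. The cyclopentenone carries oxygen on C1 and C4, on either side of C2=C3, which is the pattern of a furan oxygen plus one water. The precursor is therefore a 2-furylcarbinol bearing the (Z)-pentenyl group, and one 4π conrotatory closure delivers the whole ring with trans C4–OH and C5–pentenyl, C1 being the ketone. The oxidation levels are exchanged afterwards: C1 becomes the chain-bearing olefin carbon, its oxygen returns by hydroxyl-directed epoxidation anti to pentenyl, and C4 is oxidised to the enone carbonyl.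

Key step: step 3

Assumption: the lipase in step 4 is taken to acylate the (4R,5S) enantiomer of 6 faster (branched C5 side as the large group in the usual empirical model for secondary alcohols); the absolute configuration of recovered 7 is to be checked before going on.

Remark: the side chain is not added directly to the C1 ketone of 8, because attack anti to the neighbouring C5 pentenyl group would be expected and would give the wrong C1 epimer.

**Route**

Step 1
Reactants: 1 (3Z)-hex-3-en-1-ol
Product: 2 (3Z)-hex-3-enal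
Conditions: Dess–Martin periodinane, NaHCO3, CH2Cl2, 0 °C to rt; used at once
Reagents that add atoms: none
Why: Dess–Martin oxidation of the primary alcohol under buffered, base-free conditions should stop at the β,γ-unsaturated aldehyde without moving the Z olefin into conjugation.

Step 2
Reactants: 2 (3Z)-hex-3-enal; 3 furan
Product: 5 rac-(3Z)-1-(furan-2-yl)hex-3-en-1-ol, via 2-furyllithium 4 (not isolated)
Conditions: 3, n-BuLi, THF, 0 °C; then 2, −78 °C; H2O
Reagents that add atoms: none
Why: α-Lithiation of furan and 1,2-addition of the resulting 2-furyllithium to the aldehyde at −78 °C, where carbonyl addition should outrun enolisation; the carbinol centre forms as a racemate, which is irrelevant because it is ionised in step 3.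

Step 3
Reactants: 5 rac-(3Z)-1-(furan-2-yl)hex-3-en-1-ol
Product: 6 racemic trans-4-hydroxy-5-[(2Z)-pent-2-en-1-yl]cyclopent-2-en-1-one
Conditions: ZnCl2, dioxane/H2O 2:1 (pH 5–6), 85 °C
Reagents that add atoms: water, O
Why: ZnCl2 ionises the furfuryl alcohol to a furfuryl (oxocarbenium) cation, water adds at furan C5 and the hemiacetal opens to a 1,4-dihydroxypentadienyl cation, which closes by thermal 4π conrotatory electrocyclisation between the former furan C5 and the former carbinol carbon; this is the C4–C5 bond, joining the later ketone carbon to the pentenyl-bearing CH, while the former furan C2 becomes the C1 ketone. This is the Piancatelli rearrangement, a Nazarov-type cationic electrocyclisation that is established for alkyl 2-furylcarbinols. The one ring closed is the five-membered carbocycle, by conrotatory 4π closure of the two termini of the pentadienyl cation. Both new stereocentres, C4 (OH) and C5 (pentenyl), are controlled by conrotation of the cation with its two terminal substituents pointing outward, which should give the trans isomer only; the cation is achiral, so 6 is racemic. The step needs trans selectivity and must stop before further isomerisation to the 4-hydroxy-2-alkyl isomer, which the weakly acidic medium and limited reaction time should secure; the remote Z olefin is not conjugated with the cation and should stay untouched.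

Step 4
Reactants: 6 racemic trans-4-hydroxy-5-[(2Z)-pent-2-en-1-yl]cyclopent-2-en-1-one
Product: 7 (4S,5R)-4-hydroxy-5-[(2Z)-pent-2-en-1-yl]cyclopent-2-en-1-one
Conditions: Novozym 435 (Candida antarctica lipase B), vinyl acetate, MTBE, 30 °C, to about half conversion; chromatography
Reagents that add atoms: none
Why: Lipase-catalysed kinetic resolution by irreversible acyl transfer from vinyl acetate: one enantiomer of the secondary alcohol should be acetylated much faster, leaving (4S,5R)-7 and thereby fixing C4 and C5 in the absolute sense.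

Step 5
Reactants: 7 (4S,5R)-4-hydroxy-5-[(2Z)-pent-2-en-1-yl]cyclopent-2-en-1-one
Product: 8 (4S,5R)-4-[(tert-butyldimethylsilyl)oxy]-5-[(2Z)-pent-2-en-1-yl]cyclopent-2-en-1-one
Conditions: TBSCl, imidazole, DMF, 0 °C to rt
Reagents that add atoms: tert-butyldimethylsilyl chloride, CC(C)(C)[Si](C)(C)Cl
Why: Standard silylation of a secondary alcohol with TBSCl and imidazole, mild enough to avoid β-elimination of the C4 oxygen or migration of the ring olefin.

Step 6
Reactants: 8 (4S,5R)-4-[(tert-butyldimethylsilyl)oxy]-5-[(2Z)-pent-2-en-1-yl]cyclopent-2-en-1-one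
Product: 11 (4S,5R)-4-[(tert-butyldimethylsilyl)oxy]-5-[(2Z)-pent-2-en-1-yl]cyclopent-1-en-1-yl trifluoromethanesulfonate, via silyl enol ether 9 (not isolated), via lithium enolate 10 (not isolated)
Conditions: [(Ph3P)CuH]6 (cat.), PhMe2SiH, toluene, rt; then MeLi, THF, 0 °C; then PhNTf2, −78 °C to rt; H2O
Reagents that add atoms: N-phenylbis(trifluoromethanesulfonimide), O=S(=O)(N(c1ccccc1)S(=O)(=O)C(F)(F)F)C(F)(F)F
Why: Copper hydride catalysed 1,4-hydrosilylation of the enone gives the C1–C2 silyl enol ether regiospecifically, methyllithium releases the lithium enolate without equilibration toward C5 (which would eliminate the C4 silyloxy group), and the enolate is trapped as the enol triflate with N-phenyltriflimide; no stereocentre is touched.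

Step 7
Reactants: 11 (4S,5R)-4-[(tert-butyldimethylsilyl)oxy]-5-[(2Z)-pent-2-en-1-yl]cyclopent-1-en-1-yl trifluoromethanesulfonate; 12 methyl 8-bromooctanoate
Product: 14 methyl 8-[(4S,5S)-4-[(tert-butyldimethylsilyl)oxy]-5-[(2Z)-pent-2-en-1-yl]cyclopent-1-en-1-yl]octanoate, via alkylzinc bromide 13 (not isolated)
Conditions: 12, Zn dust, I2 (cat.), DMA, 70 °C; then 11, PdCl2(dppf) (cat.), THF/DMA, 50 °C
Reagents that add atoms: none
Why: Negishi coupling: zinc insertion into the primary bromide tolerates the ester, and PdCl2(dppf) should couple the alkylzinc with the enol triflate faster than β-hydride elimination, placing the carboxyl chain on C1 of the C1=C2 olefin.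

Step 8
Reactants: 14 methyl 8-[(4S,5S)-4-[(tert-butyldimethylsilyl)oxy]-5-[(2Z)-pent-2-en-1-yl]cyclopent-1-en-1-yl]octanoate
Product: 15 methyl 8-[(4S,5S)-4-hydroxy-5-[(2Z)-pent-2-en-1-yl]cyclopent-1-en-1-yl]octanoate
Conditions: HF·pyridine, pyridine, THF, 0 °C to rt
Reagents that add atoms: none
Why: Fluoride cleavage of the secondary silyl ether with pyridine-buffered HF, which should leave the ester and both olefins intact and frees the C4 hydroxyl as directing group.

Step 9
Reactants: 15 methyl 8-[(4S,5S)-4-hydroxy-5-[(2Z)-pent-2-en-1-yl]cyclopent-1-en-1-yl]octanoate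
Product: 16 methyl 8-[(1S,2R,3S,5R)-3-hydroxy-2-[(2Z)-pent-2-en-1-yl]-6-oxabicyclo[3.1.0]hexan-1-yl]octanoate (epoxide oxygen cis to the hydroxyl, trans to pentenyl)
Conditions: VO(acac)2 (cat.), t-BuOOH (decane), CH2Cl2, 0 °C to rt
Reagents that add atoms: tert-butyl hydroperoxide, CC(C)(C)OO
Why: Vanadium-catalysed hydroxyl-directed epoxidation of a trans-2-substituted cyclopent-3-enol: the peroxide is delivered to the ring olefin from the face of the C4 hydroxyl, which is also the face anti to the neighbouring C5 pentenyl group, so the C1–O bond is set trans to pentenyl and the chain cis to it, and the trisubstituted homoallylic ring olefin should react well before the remote Z olefin.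

Step 10
Reactants: 16 methyl 8-[(1S,2R,3S,5R)-3-hydroxy-2-[(2Z)-pent-2-en-1-yl]-6-oxabicyclo[3.1.0]hexan-1-yl]octanoate
Product: 18 methyl 8-[(1R,5S)-1-hydroxy-4-oxo-5-[(2Z)-pent-2-en-1-yl]cyclopent-2-en-1-yl]octanoate, via epoxy ketone 17 (not isolated)
Conditions: Dess–Martin periodinane, NaHCO3, CH2Cl2, 0 °C; then Et3N, 0 °C, short contact
Reagents that add atoms: none
Why: Dess–Martin oxidation gives the 3,4-epoxycyclopentanone, which with triethylamine should undergo β-elimination (E1cB-type epoxide opening, the known route from 3,4-epoxycyclopentanones to 4-hydroxycyclopent-2-enones) through the unhindered C3 methylene, the only α-position with a hydrogen anti to the epoxide C–O bond, giving the C2=C3 enone and the tertiary C1 alcohol with C1 and C5 unchanged.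

Step 11
Reactants: 18 methyl 8-[(1R,5S)-1-hydroxy-4-oxo-5-[(2Z)-pent-2-en-1-yl]cyclopent-2-en-1-yl]octanoate
Product: 19 methyl 8-[(1R,5S)-1-(acetyloxy)-4-oxo-5-[(2Z)-pent-2-en-1-yl]cyclopent-2-en-1-yl]octanoate
Conditions: Ac2O, Sc(OTf)3 (cat.), MeCN, −20 °C
Reagents that add atoms: acetic anhydride, CC(=O)OC(C)=O
Why: Sc(OTf)3-catalysed acetylation with acetic anhydride esterifies tertiary alcohols at low temperature without base, so C5 (now α to the ketone) should not epimerise and acetate is not lost by β-elimination, while ionisation at C1 is disfavoured because the cation would sit next to the electron-poor enone.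

Step 12
Reactants: 19 methyl 8-[(1R,5S)-1-(acetyloxy)-4-oxo-5-[(2Z)-pent-2-en-1-yl]cyclopent-2-en-1-yl]octanoate
Product: 20 8-[(1R,5S)-1-(acetyloxy)-4-oxo-5-[(2Z)-pent-2-en-1-yl]cyclopent-2-en-1-yl]octanoic acid
Conditions: Novozym 435, phosphate buffer pH 7/acetone, 30 °C
Reagents that add atoms: water, O
Why: Lipase-catalysed hydrolysis at neutral pH should cleave the unhindered fatty acid methyl ester while the tertiary acetate is not accepted by the enzyme, avoiding the basic conditions that would epimerise C5 or eliminate acetate.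

**Compound list**

1 | (3Z)-hex-3-en-1-ol | CC/C=C\CCO | starting material
2 | (3Z)-hex-3-enal | CC/C=C\CC=O | intermediate
3 | furan | c1ccoc1 | starting material
4 | 2-furyllithium | [Li]c1ccco1 | intermediate
5 | rac-(3Z)-1-(furan-2-yl)hex-3-en-1-ol | CC/C=C\CC(O)c1ccco1 | intermediate
6 | racemic trans-4-hydroxy-5-[(2Z)-pent-2-en-1-yl]cyclopent-2-en-1-one (both enantiomers written) | CC/C=C\C[C@@H]1[C@@H](O)C=CC1=O.CC/C=C\C[C@H]1[C@H](O)C=CC1=O | intermediate
7 | (4S,5R)-4-hydroxy-5-[(2Z)-pent-2-en-1-yl]cyclopent-2-en-1-one | CC/C=C\C[C@@H]1[C@@H](O)C=CC1=O | intermediate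
8 | (4S,5R)-4-[(tert-butyldimethylsilyl)oxy]-5-[(2Z)-pent-2-en-1-yl]cyclopent-2-en-1-one | CC/C=C\C[C@@H]1[C@@H](O[Si](C)(C)C(C)(C)C)C=CC1=O | intermediate
9 | {[(4S,5R)-4-[(tert-butyldimethylsilyl)oxy]-5-[(2Z)-pent-2-en-1-yl]cyclopent-1-en-1-yl]oxy}dimethyl(phenyl)silane | CC/C=C\C[C@@H]1[C@@H](O[Si](C)(C)C(C)(C)C)CC=C1O[Si](C)(C)c1ccccc1 | intermediate
10 | lithium (4S,5R)-4-[(tert-butyldimethylsilyl)oxy]-5-[(2Z)-pent-2-en-1-yl]cyclopent-1-en-1-olate | CC/C=C\C[C@@H]1[C@@H](O[Si](C)(C)C(C)(C)C)CC=C1O[Li] | intermediate
11 | (4S,5R)-4-[(tert-butyldimethylsilyl)oxy]-5-[(2Z)-pent-2-en-1-yl]cyclopent-1-en-1-yl trifluoromethanesulfonate | CC/C=C\C[C@@H]1[C@@H](O[Si](C)(C)C(C)(C)C)CC=C1OS(=O)(=O)C(F)(F)F | intermediate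
12 | methyl 8-bromooctanoate | COC(=O)CCCCCCCBr | starting material
13 | bromo(8-methoxy-8-oxooctyl)zinc | COC(=O)CCCCCCC[Zn]Br | intermediate
14 | methyl 8-[(4S,5S)-4-[(tert-butyldimethylsilyl)oxy]-5-[(2Z)-pent-2-en-1-yl]cyclopent-1-en-1-yl]octanoate | CC/C=C\C[C@@H]1[C@@H](O[Si](C)(C)C(C)(C)C)CC=C1CCCCCCCC(=O)OC | intermediate
15 | methyl 8-[(4S,5S)-4-hydroxy-5-[(2Z)-pent-2-en-1-yl]cyclopent-1-en-1-yl]octanoate | CC/C=C\C[C@@H]1[C@@H](O)CC=C1CCCCCCCC(=O)OC | intermediate
16 | methyl 8-[(1S,2R,3S,5R)-3-hydroxy-2-[(2Z)-pent-2-en-1-yl]-6-oxabicyclo[3.1.0]hexan-1-yl]octanoate | CC/C=C\C[C@@H]1[C@@H](O)C[C@H]2O[C@@]12CCCCCCCC(=O)OC | intermediate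
17 | methyl 8-[(1S,2S,5R)-3-oxo-2-[(2Z)-pent-2-en-1-yl]-6-oxabicyclo[3.1.0]hexan-1-yl]octanoate | CC/C=C\C[C@@H]1C(=O)C[C@H]2O[C@@]12CCCCCCCC(=O)OC | intermediate
18 | methyl 8-[(1R,5S)-1-hydroxy-4-oxo-5-[(2Z)-pent-2-en-1-yl]cyclopent-2-en-1-yl]octanoate | CC/C=C\C[C@@H]1C(=O)C=C[C@@]1(CCCCCCCC(=O)OC)O | intermediate
19 | methyl 8-[(1R,5S)-1-(acetyloxy)-4-oxo-5-[(2Z)-pent-2-en-1-yl]cyclopent-2-en-1-yl]octanoate | CC/C=C\C[C@@H]1C(=O)C=C[C@@]1(CCCCCCCC(=O)OC)OC(C)=O | intermediate
20 | 8-[(1R,5S)-1-(acetyloxy)-4-oxo-5-[(2Z)-pent-2-en-1-yl]cyclopent-2-en-1-yl]octanoic acid | CC/C=C\C[C@@H]1C(=O)C=C[C@@]1(CCCCCCCC(=O)O)OC(C)=O | target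

**Counts and risks**

Total step count: 12. Longest linear sequence: 12 steps (steps 1 to 12; the zinc reagent of step 7 is made in the same flask).

Steps most likely to fail:

Step 10. The β-elimination may run toward C5 instead of C3, giving the tetrasubstituted enone isomer, and the amine may epimerise C5 once the enone has formed. The fallback sets out from 16 and avoids any base in the presence of the ketone. The epoxide is opened at its less substituted carbon C2 with sodium phenylselenide (PhSeSePh, NaBH4, EtOH) to the trans hydroxy selenide F1. Oxidation with H2O2 gives the selenoxide F2, whose syn-elimination can only run toward C3 because C1 carries no hydrogen, and delivers the enediol F3. MnO2 in CH2Cl2 then oxidises the secondary allylic alcohol selectively and the route is rejoined at 18.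

Step 4. The enzyme may discriminate the enantiomers poorly, or acylate the wanted one. The fallback sets out from 6: the racemate is silylated as in step 5 to the racemic silyl ether F4, and the enantiomers are separated by preparative chromatography on a chiral stationary phase (supercritical CO2/alcohol eluent). The (4S,5R) fraction is 8, where the route is rejoined.

Step 3. The furfuryl cation may polymerise, or the product may isomerise further to the 4-hydroxy-2-alkyl isomer during the long heating that alkyl carbinols need. The fallback sets out from 1 and 4 and forms the same C4–C5 bond by aldol addition instead of electrocyclisation. Alcohol 1 is converted with CBr4/PPh3 into (3Z)-1-bromohex-3-ene F5, which alkylates 2-furyllithium 4 to 2-[(3Z)-hex-3-en-1-yl]furan F6. Photooxygenation of the furan (O2, tetraphenylporphyrin, light, CH2Cl2, −78 °C) gives the endoperoxide F7, and reduction with Me2S gives (2Z,7Z)-4-oxodeca-2,7-dienal F8. Intramolecular aldol addition of the ketone α-methylene to the aldehyde in phosphate buffer (pH 7–8)/dioxane returns to the route at 6.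

Further compounds
F1 | step 10 | methyl 8-[1,4-dihydroxy-5-[(2Z)-pent-2-en-1-yl]-2-(phenylselanyl)cyclopentyl]octanoate, selenium trans to the C1 hydroxyl, other centres as in 16 | CC/C=C\C[C@@H]1[C@@H](O)C[C@H]([Se]c2ccccc2)[C@@]1(CCCCCCCC(=O)OC)O
F2 | step 10 | selenoxide of F1 | CC/C=C\C[C@@H]1[C@@H](O)C[C@H]([Se](=O)c2ccccc2)[C@@]1(CCCCCCCC(=O)OC)O
F3 | step 10 | methyl 8-[(1R,4S,5R)-1,4-dihydroxy-5-[(2Z)-pent-2-en-1-yl]cyclopent-2-en-1-yl]octanoate | CC/C=C\C[C@@H]1[C@@H](O)C=C[C@@]1(CCCCCCCC(=O)OC)O
F4 | step 4 | racemic trans-4-[(tert-butyldimethylsilyl)oxy]-5-[(2Z)-pent-2-en-1-yl]cyclopent-2-en-1-one (both enantiomers written) | CC/C=C\C[C@@H]1[C@@H](O[Si](C)(C)C(C)(C)C)C=CC1=O.CC/C=C\C[C@H]1[C@H](O[Si](C)(C)C(C)(C)C)C=CC1=O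
F5 | step 3 | (3Z)-1-bromohex-3-ene | CC/C=C\CCBr
F6 | step 3 | 2-[(3Z)-hex-3-en-1-yl]furan | CC/C=C\CCc1ccco1
F7 | step 3 | 1-[(3Z)-hex-3-en-1-yl]-2,3,7-trioxabicyclo[2.2.1]hept-5-ene (racemic) | CC/C=C\CCC12OOC(O1)C=C2
F8 | step 3 | (2Z,7Z)-4-oxodeca-2,7-dienal | CC/C=C\CCC(=O)/C=C\C=O
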